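The flask should be stopped at the end of the feed, 4.0 min. The gamma reading there stands above its neighbours, and so does the zeta reading.

| flask | substrate | partner | second reagent | third reagent | remark | time |
|---|---|---|---|---|---|---|
| zeta | 0.34 mM | 0.70 equiv | 1.1 equiv | 1.3 equiv (fed, over 4.0 min) | run made earlier |  |
| gamma | 0.75 mM | 0.70 equiv | 1.1 equiv | 1.3 equiv (fed, over 4.0 min) | run made earlier |  |
| flask | 0.50 mM | 0.700 equiv | 1.10 equiv | 1.30 equiv (fed, over 4.0 min) |  | 50 min |

| run | time / min | target / % | substrate / % |
|---|---|---|---|
| zeta | 0.833 | 3.0 | 72.2 |
| zeta | 4.00 | 15.6 | 40.5 |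
| zeta | 15.0 | 1.0 | 30.2 |
| zeta | 60.0 | 0 | 29.0 |
| gamma | 0.833 | 11.0 | 56.6 |
| gamma | 4.00 | 25.2 | 34.8 |
| gamma | 15.0 | 1.7 | 29.4 |
| gamma | 60.0 | 1.3 | 28.9 |

(each reading ± 1 percentage point)

* the best time, 50 min at the latest, for target
* the amount of target, in percent of the substrate charged, at that time

The reckoning starts from the share of consumed substrate that stands as target at the end of the feed:

zeta: 26.2%
gamma: 38.7%

Objection: this share is no constant. It is larger in gamma, the more concentrated run. Read as a power of the starting concentration, it has the order

n = 0.491

So this flask is estimated at 31.7% as its target share s, the target held at the end of the feed per substrate consumed by then.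

Objection: the substrate consumed in this flask is unread. Interpolating the two runs in the logarithm of concentration leaves

substrate at the end of the feed: 37.7%
target: 19.7%

Objection: can the partner carry that turnover? Substrate ends at 29.0% in zeta and 28.9% in gamma, against 30.0% if partner is the limiting reagent, taken one to one. The turnover of 62.3% stays below the charge of 0.700.

One doubt stays open: no reading lies between 0.833 min and 4.00 min, so the peak may stand before the end of the feed.

The forecast gives 20.3% at 4 min: “The best time should therefore fall close to the end of the feed, not late.”

The flask peaks at 3.64 min with 20.5%.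

    2 third reagent → homo dimer (k = 13.0 M⁻¹ s⁻¹)
    substrate + partner → intermediate A (k = 36.0 M⁻¹ s⁻¹)
    second reagent + intermediate A → intermediate B (k = 120 M⁻¹ s⁻¹)
    intermediate B → side product (k = 0.00780 s⁻¹)
    third reagent + intermediate B ⇌ target (K = 5300 M⁻¹, k = 370 M⁻¹ s⁻¹)

At 4.00 min the flask holds 20.4% target and 37.1% substrate, a share of 32.4%. The neighbour flask is charged with 0.280 equiv of partner, other charges as in the flask. The same reckoning, with turnover put at the partner charge, gives 72.0% substrate at the end and 8.87% target. At 50.0 min the neighbour flask holds 72.0% substrate and 0% partner. The peak of the neighbour flask reaches 9.59%, which is 34.2% of the substrate equivalent of its partner charge.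

Readings and results were generated by integration for an exercise, noise included.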